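Remark on the chemistry: the SMILES has no stereogenic element and the tether is read as thirteen CH2 groups (C28H38O8). 3-Methoxy-2-methylphenol and pentadecanedioic acid are taken as commercial.

## Structural features

The target consists of two fully substituted 1,4-benzoquinone rings whose C3 atoms are joined by an unbranched, saturated chain of thirteen methylene groups. Ring A carries OH at C2 (next to the chain carbon C3), OCH3 at C5 and CH3 at C6; ring B carries OH at C2' and C5' and CH3 at C6', so the rings differ by a single O-methyl group. There is no stereocentre and no stereogenic double bond, so nothing has to be controlled stereochemically. The hydroxyquinones are vinylogous acids that chelate metals and are degraded by strong nucleophiles and reductants, and the ring A methoxy group is a vinylogous ester that hydroxide cleaves. The real difficulty is the combination of hexasubstitution of both rings with the need to place one methyl ether on one of four almost equivalent enolic oxygens, each flanked by a carbonyl and an alkyl-bearing carbon, in two rings that are thirteen carbons apart and cannot influence each other. The key step exploits the position of the chain-bearing carbon in each ring (C3 of ring A, C3' of ring B): it lies between the enolic C–OH and a carbonyl carbon, the one site at which a 2-hydroxy-1,4-benzoquinone with a C–H there accepts a nucleophilic alkyl radical. With the chain removed, each ring is a small hydroxyquinone with a single C–H, and thirteen chain carbons plus two carboxyl carbons make a C15 α,ω-diacid. In one sentence: the finished, unprotected ring A is attached last, by addition of the primary radical released on decarboxylation of acid 8 to the only C–H carbon of hydroxy(methoxy)quinone 5.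

## Logic of the disconnections

**9 ⇒ 8 + 5.** The bond cut is C3 (ring A)–C1 (tether). Cutting here removes ring A as a complete unit that already holds its methyl ether in the correct place, so no reaction ever has to choose among the four ring oxygens of 9. The gain is that a C28 bis-quinone falls into a C21 acid and a C8 quinone, with no protecting group and no late arene oxidation. The demand on the forward step is that the radical formed from 8 by loss of CO2 adds to the single C–H carbon of 5 and that the adduct is reoxidised, all in the presence of three free enolic OH groups.

**8 ⇒ 6 + 7.** The bond cut is C3' (ring B)–C13 (tether), by the same reaction type. 7 supplies all thirteen tether carbons; its two carboxyl carbons are lost as CO2 in this step and the next. The gain is a commercial chain and a C7 quinone. The demand is that only one carboxyl group of 7 reacts, which is met by using 7 in excess and recovering it.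

**6 ⇒ 5.** The bond cut is O–CH3. Both ring units then come from one precursor, and the only difference between ring A and ring B becomes whether this hydrolysis is carried out before the chain is attached. The demand is clean cleavage of a vinylogous ester without degradation of the hydroxyquinone.

**5 ⇒ 3 (through 4).** This is a change of oxidation level and removal of three O-acetyl groups. 5 is the oxidised form of 4, and 4 is stored as its air-stable ester 3. The demand is deacylation without base-induced air oxidation or ether cleavage.

**3 ⇒ 2.** The bond cut is C5–O. It is formed by conjugate addition of acetate to the quinone with reductive aromatisation. The demand is regiochemical: the oxygen must enter para to the methoxy-bearing carbon, not para to the methyl-bearing carbon.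

**2 ⇒ 1.** The bond cut is C4–O, formed by oxidation of the free para position of a phenol. 1 already contains the adjacent OCH3/CH3 pair of ring A.

## Other disconnections considered

**Alternative 1:** (the first that comes to mind) Cut both ring–chain bonds at the arene oxidation level. Forward: twofold alkylation of a lithiated tetra-O-methylated methylarene with a C13 α,ω-dihalide would give 1,13-bis(2,3,5,6-tetramethoxy-4-methylphenyl)tridecane A1, and oxidative demethylation would give the bis(dimethoxyquinone) A2. The weakness is the end game: three of the four methoxy groups of A2 must be hydrolysed and the survivor must be the one next to CH3 in one ring. All four are vinylogous esters flanked by a carbonyl and an alkyl-bearing carbon, so there is no structural basis for selection and a statistical mixture of constitutional isomers is expected. Curing this needs two differently protected arenes joined one after the other to an unsymmetrical chain, which roughly doubles the step count. The chosen plan never creates the problem.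

**Alternative 2:** Build each hexasubstituted ring from a four-membered ring. Forward: a squarate diester and a C13 α,ω-dimetal reagent would give the bis(cyclobutenedione) A3. Addition of the vinyllithium reagent A4 to the more electrophilic carbonyl of each dione, thermal 4π ring opening to the dienylketene, 6π ring closure and oxidation would give the bis-quinone A5. This closes both rings with the oxygens para and the OCH3/CH3 pair adjacent. It was not chosen for three reasons: both rings come out identical, so one of two remote, equivalent methyl ethers must still be cleaved statistically; the β-alkoxyvinyllithium A4 is prone to β-elimination; and the regiochemistry of carbonyl addition has to be right twice. The route would be about twice as long as the chosen one.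

**Alternative 3:** Cut each ring B-type ring into two α-keto ester units. Forward: crossed double Claisen condensation of the bis(α-keto ester) A6 with ethyl 2-oxobutanoate would give the cyclohexane-1,2,4,5-tetraone tautomer, that is the bis(dihydroxyquinone) A7, directly at the right oxidation level. Two problems remain: homo-condensation competes with crossed condensation at both chain ends, and A7 must then be O-methylated once, next to CH3 and not next to the chain, on one of four equivalent hydroxyls. The chosen plan decides that regiochemistry in a C8 precursor instead.

Key step: step 6

## Route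

Step 1
Reactants: 1 3-methoxy-2-methylphenol
Product: 2 2-methoxy-3-methyl-1,4-benzoquinone
Conditions: K2[ON(SO3)2] (2.2 equiv), KH2PO4, H2O/acetone, 0 °C to rt
Reagents that add atoms: Fremy's salt (dipotassium nitrosodisulfonate), [K+].[K+].[O]N(S(=O)(=O)[O-])S(=O)(=O)[O-]
Why: Teuber oxidation: the nitroxyl radical abstracts the phenolic hydrogen, a second equivalent adds at the free para carbon and loss of imidodisulfonate gives the quinone; because the para position is unsubstituted the 1,4-quinone is expected, not the ortho-quinone.

Step 2
Reactants: 2 2-methoxy-3-methyl-1,4-benzoquinone
Product: 3 5-methoxy-6-methylbenzene-1,2,4-triyl triacetate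
Conditions: Ac2O, H2SO4 (cat.), rt
Reagents that add atoms: acetic anhydride, CC(=O)OC(C)=O
Why: Thiele–Winter acetoxylation (acid-activated 1,4-addition of acetate, enolisation, acetylation); the C2 methoxy group makes the C4 carbonyl a vinylogous ester, so the C1 enone is the more electrophilic and acetate should enter at C5, para to the methoxy-bearing carbon, as in methoxy-1,4-benzoquinone itself.

Step 3
Reactants: 3 5-methoxy-6-methylbenzene-1,2,4-triyl triacetate
Product: 5 5-hydroxy-2-methoxy-3-methyl-1,4-benzoquinone, via 5-methoxy-6-methylbenzene-1,2,4-triol 4 (not isolated)
Conditions: HCl (cat.), MeOH, reflux, N2; evaporate; FeCl3, H2O, rt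
Reagents that add atoms: none
Why: Acid-catalysed transesterification frees the three phenols without exposing the air-sensitive triol 4 as its anion, and FeCl3 then oxidises the 1,2,4-triol to the 2-hydroxy-1,4-quinone tautomer; methanol is removed before the oxidation so that the vinylogous acid is not re-esterified.

Step 4
Reactants: 5 5-hydroxy-2-methoxy-3-methyl-1,4-benzoquinone
Product: 6 2,5-dihydroxy-3-methyl-1,4-benzoquinone
Conditions: NaOH (2 M, aq), 60 °C; then HCl to pH 1
Reagents that add atoms: sodium hydroxide, [Na+].[OH-]
Why: Vinylogous ester hydrolysis by addition–elimination: hydroxide adds at C2 and expels methoxide, and the resulting dianion of 6 is a doubly vinylogous carboxylate that resists further attack until acidification.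

Step 5
Reactants: 6 2,5-dihydroxy-3-methyl-1,4-benzoquinone; 7 pentadecanedioic acid (4 equiv)
Product: 8 14-(2,5-dihydroxy-4-methyl-3,6-dioxocyclohexa-1,4-dien-1-yl)tetradecanoic acid
Conditions: AgNO3 (0.3 equiv), (NH4)2S2O8 (1.5 equiv), MeCN/H2O 1:1, 70 °C
Reagents that add atoms: none
Why: Silver-catalysed persulfate decarboxylative alkylation of a quinone (Jacobsen–Torssell reaction): the primary radical from one carboxyl group of 7 adds at C6, the only unsubstituted carbon of 6, and the adduct is reoxidised to the quinone; the excess of 7 keeps its second carboxyl group largely unused and the surplus is recovered.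

Step 6
Reactants: 8 14-(2,5-dihydroxy-4-methyl-3,6-dioxocyclohexa-1,4-dien-1-yl)tetradecanoic acid; 5 5-hydroxy-2-methoxy-3-methyl-1,4-benzoquinone (2.5 equiv)
Product: 9 2-hydroxy-5-methoxy-6-methyl-3-[13-(2,5-dihydroxy-4-methyl-3,6-dioxocyclohexa-1,4-dien-1-yl)tridecyl]-1,4-benzoquinone (target)
Conditions: AgNO3 (0.3 equiv), (NH4)2S2O8 (2 equiv), MeCN/H2O 1:1, 70 °C
Reagents that add atoms: none
Why: Divalent silver, formed from AgNO3 and persulfate, oxidises the carboxylate of 8, and loss of CO2 leaves a primary radical at the former C2 of the acid chain. This nucleophilic radical adds to C6 of 5, the only hydrogen-bearing ring carbon and the β-carbon of the C4 enone, giving a radical at C5 that is stabilised by the hydroxyl group and the C4 carbonyl. Oxidation of that radical by divalent silver or persulfate and loss of the C6 proton restore the quinone, so ring A is never taken to the hydroquinone level. The closest known reaction types are the silver/persulfate decarboxylative alkylation of quinones (Jacobsen–Torssell, also called Kochi–Anderson), which is used on 2-hydroxy-1,4-quinones, and the alkylation of 2,5-dihydroxy-1,4-benzoquinone with diacyl peroxides. No ring is closed and no stereocentre is formed. The step needs C–C bond formation at C6 of 5 in preference to attack at the fully substituted ring B of 8, at substituted carbons of 5 or at carbonyl oxygen; this is secured because C6 is the only carbon whose adduct can return to a quinone by proton loss, and because 5 is used in excess. The position of the single methyl ether is carried in unchanged from 5, so ring A is distinguished from ring B by the order of steps 5 and 6, not by a late reaction among four similar oxygens.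

## Compound list

1 | 3-methoxy-2-methylphenol | COc1cccc(O)c1C | starting material
2 | 2-methoxy-3-methyl-1,4-benzoquinone | COC1=C(C)C(=O)C=CC1=O | intermediate
3 | 5-methoxy-6-methylbenzene-1,2,4-triyl triacetate | CC(=O)Oc1cc(OC(C)=O)c(OC)c(C)c1OC(C)=O | intermediate
4 | 5-methoxy-6-methylbenzene-1,2,4-triol | COc1c(C)c(O)c(O)cc1O | intermediate (not isolated)
5 | 5-hydroxy-2-methoxy-3-methyl-1,4-benzoquinone | COC1=C(C)C(=O)C(O)=CC1=O | intermediate
6 | 2,5-dihydroxy-3-methyl-1,4-benzoquinone | CC1=C(O)C(=O)C=C(O)C1=O | intermediate
7 | pentadecanedioic acid | OC(=O)CCCCCCCCCCCCCC(O)=O | starting material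
8 | 14-(2,5-dihydroxy-4-methyl-3,6-dioxocyclohexa-1,4-dien-1-yl)tetradecanoic acid | CC1=C(O)C(=O)C(CCCCCCCCCCCCCC(O)=O)=C(O)C1=O | intermediate
9 | 2-hydroxy-5-methoxy-6-methyl-3-[13-(2,5-dihydroxy-4-methyl-3,6-dioxocyclohexa-1,4-dien-1-yl)tridecyl]-1,4-benzoquinone | COC1=C(C)C(=O)C(O)=C(CCCCCCCCCCCCCC2=C(O)C(=O)C(C)=C(O)C2=O)C1=O | target

## Step count and risk

Total step count: 6. Longest linear sequence: 6 steps (1 → 2 → 3 → 5 → 6 → 8 → 9); 5 is used twice, in steps 4 and 6.

**Step 6 (key step).** The radical may be lost to hydrogen abstraction, over-oxidation or dimerisation before it is trapped. The hydroxyquinones may be degraded oxidatively by sulfate radical anion. The silver catalyst may be withdrawn by salt formation with the acidic hydroxyquinones, so that decarboxylation stalls. The fallback changes the polarity of the bond formation and sets out from 6. Commercial tridecane-1,13-diol is oxidised (TEMPO cat., PhI(OAc)2, CH2Cl2) to tridecanedial F1. Compound 6, whose C6 is the central carbon of an enolised 1,3-dicarbonyl unit, is condensed with an excess of F1 in a three-component reductive alkylation (Knoevenagel condensation, then transfer hydrogenation of the alkylidene intermediate; L-proline cat., Hantzsch ester, CH2Cl2, rt) to give 13-(2,5-dihydroxy-4-methyl-3,6-dioxocyclohexa-1,4-dien-1-yl)tridecanal F2. The same reductive alkylation of 5 with F2 returns to the route at 9.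

**Step 5.** Both carboxyl groups of 7 may react, tying two molecules of 6 to one chain, and conversion may be low for the same reasons as in step 6. The fallback sets out from 7 and differentiates the chain ends by protection while changing the radical source. Partial esterification (MeOH, H2SO4 cat.) gives 15-methoxy-15-oxopentadecanoic acid F3. DCC and H2O2 (CH2Cl2, 0 °C) convert it into bis(15-methoxy-15-oxopentadecanoyl) peroxide F4. Thermolysis of F4 with 6 in AcOH at 95 °C (alkylation of a hydroxyquinone by a diacyl peroxide) gives methyl 14-(2,5-dihydroxy-4-methyl-3,6-dioxocyclohexa-1,4-dien-1-yl)tetradecanoate F5. Saponification (LiOH, THF/H2O; then HCl) returns to the route at 8.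

**Step 2.** Acetate may enter at C6 (para to the methyl-bearing carbon) to some extent, which would place the hydroxyl group of 5 on the wrong carbon. The fallback fixes both new C–O bonds by the directing groups of 1 and sets out from 1. Bromination (Br2, 2 equiv, AcOH) at the two positions that are ortho/para to both OH and OCH3 gives 4,6-dibromo-3-methoxy-2-methylphenol F6. Copper-catalysed etherification (BnOH, CuI, 1,10-phenanthroline, Cs2CO3, toluene, 110 °C) gives 4,6-bis(benzyloxy)-3-methoxy-2-methylphenol F7. Hydrogenolysis (H2, Pd/C, EtOAc) returns to the route at 4, which is oxidised with FeCl3 as in step 3 to give 5.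

## Further compounds

F1 | step 6 | tridecanedial | O=CCCCCCCCCCCCC=O
F2 | step 6 | 13-(2,5-dihydroxy-4-methyl-3,6-dioxocyclohexa-1,4-dien-1-yl)tridecanal | CC1=C(O)C(=O)C(CCCCCCCCCCCCC=O)=C(O)C1=O
F3 | step 5 | 15-methoxy-15-oxopentadecanoic acid | COC(=O)CCCCCCCCCCCCCC(O)=O
F4 | step 5 | bis(15-methoxy-15-oxopentadecanoyl) peroxide | COC(=O)CCCCCCCCCCCCCC(=O)OOC(=O)CCCCCCCCCCCCCC(=O)OC
F5 | step 5 | methyl 14-(2,5-dihydroxy-4-methyl-3,6-dioxocyclohexa-1,4-dien-1-yl)tetradecanoate | CC1=C(O)C(=O)C(CCCCCCCCCCCCCC(=O)OC)=C(O)C1=O
F6 | step 2 | 4,6-dibromo-3-methoxy-2-methylphenol | COc1c(Br)cc(Br)c(O)c1C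
F7 | step 2 | 4,6-bis(benzyloxy)-3-methoxy-2-methylphenol | COc1c(OCc2ccccc2)cc(OCc2ccccc2)c(O)c1C
A1 | alternative 1 | 1,13-bis(2,3,5,6-tetramethoxy-4-methylphenyl)tridecane | Cc1c(OC)c(OC)c(CCCCCCCCCCCCCc2c(OC)c(OC)c(C)c(OC)c2OC)c(OC)c1OC
A2 | alternative 1 | 3,3'-(tridecane-1,13-diyl)bis(2,5-dimethoxy-6-methyl-1,4-benzoquinone) | COC1=C(C)C(=O)C(OC)=C(CCCCCCCCCCCCCC2=C(OC)C(=O)C(C)=C(OC)C2=O)C1=O
A3 | alternative 2 | 4,4'-(tridecane-1,13-diyl)bis(3-tert-butoxycyclobut-3-ene-1,2-dione) | CC(C)(C)OC1=C(CCCCCCCCCCCCCC2=C(OC(C)(C)C)C(=O)C2=O)C(=O)C1=O
A4 | alternative 2 | (E)-1-methoxyprop-1-en-2-yllithium | [Li]/C(C)=C\OC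
A5 | alternative 2 | 3,3'-(tridecane-1,13-diyl)bis(2-tert-butoxy-5-methoxy-6-methyl-1,4-benzoquinone) | COC1=C(C)C(=O)C(OC(C)(C)C)=C(CCCCCCCCCCCCCC2=C(OC(C)(C)C)C(=O)C(C)=C(OC)C2=O)C1=O
A6 | alternative 3 | diethyl 2,18-dioxononadecanedioate | CCOC(=O)C(=O)CCCCCCCCCCCCCCCC(=O)C(=O)OCC
A7 | alternative 3 | 3,3'-(tridecane-1,13-diyl)bis(2,5-dihydroxy-6-methyl-1,4-benzoquinone) | CC1=C(O)C(=O)C(CCCCCCCCCCCCCC2=C(O)C(=O)C(C)=C(O)C2=O)=C(O)C1=O
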